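The spiro N,O-ketal carbon is cut from its aryl, nitrogen and oxygen partners at once. Its five-membered naphtho[1,8-bc]furan ring (O, spiro C, naphthalene C1, C8a, C8) is drawn from a flat, achiral six-membered naphtho[1,8-de][1,2]oxazine that holds the same five atoms plus one nitrogen and comes from peri C–H oxygenation of a 2-naphthol aldoxime. In one operation an ortho-lithiated benzamide breaks the N–O bond and adds to the nitrile so unmasked. A chiral phosphoric acid then expels the ring nitrogen as ammonia while lactam and furan close on the new stereocentre. The step exploits the peri C1/C8 geometry and the acyl oxidation level hidden in the oxime carbon.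

Key step: step 6

Locants: naphthalene C1 carries the spiro carbon, C2 the free hydroxyl, C6 the methyl group and C8 the ring oxygen (O8).
Assumption: the sense of induction of the phosphoric acid cannot be derived with certainty. (R)-TRIP is written, and its mirror image is used if the ECD comparison of 15 calls for it.

Step 1
Reactants: 1 3-methoxybenzoyl chloride; 2 2-[(tert-butyldimethylsilyl)oxy]ethan-1-amine
Product: 3 N-{2-[(tert-butyldimethylsilyl)oxy]ethyl}-3-methoxybenzamide
Conditions: Et3N, CH2Cl2, 0 °C → rt
Reagents that add atoms: none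
Why: Schotten–Baumann-type N-acylation of a primary amine by an acid chloride, which leaves the silyl ether untouched.

Step 2
Reactants: 4 6-methylnaphthalen-2-ol
Product: 5 2-hydroxy-6-methylnaphthalene-1-carbaldehyde
Conditions: MgCl2, Et3N, (CH2O)n, MeCN, reflux; then 1 M HCl
Reagents that add atoms: paraformaldehyde (as formaldehyde), C=O
Why: In the Casnati–Skattebøl ortho-formylation the magnesium naphtholate delivers formaldehyde to C1, the more nucleophilic ortho position of a 2-naphthol, and a second formaldehyde oxidises the carbinol by hydride transfer.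

Step 3
Reactants: 5 2-hydroxy-6-methylnaphthalene-1-carbaldehyde
Product: 6 (E)-2-hydroxy-6-methylnaphthalene-1-carbaldehyde oxime
Conditions: NH2OH·HCl, NaOAc, EtOH/H2O, rt
Reagents that add atoms: hydroxylamine hydrochloride, NO.Cl
Why: Oxime condensation, in which the E isomer is favoured by the O–H···N hydrogen bond from the C2 hydroxyl.

Step 4
Reactants: 6 (E)-2-hydroxy-6-methylnaphthalene-1-carbaldehyde oxime
Product: 8 8-methylnaphtho[1,8-de][1,2]oxazin-4-ol, via quinone nitrosomethide 7 (not isolated)
Conditions: PhI(OAc)2, t-BuOH, rt, high dilution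
Reagents that add atoms: none
Why: Iodine(III) oxidation gives o-naphthoquinone nitrosomethide 7, whose O=N–C=C1–C8a=C8 triene closes by 6π-oxa-electrocyclisation onto the peri carbon and re-aromatises by tautomerisation, a peri-cyclisation known for 2-hydroxy-1-naphthaldehyde oximes, while dilution and the non-nucleophilic alcohol hold back dimerisation and solvent capture.

Step 5
Reactants: 8 8-methylnaphtho[1,8-de][1,2]oxazin-4-ol
Product: 9 4-[(tert-butyldimethylsilyl)oxy]-8-methylnaphtho[1,8-de][1,2]oxazine
Conditions: TBSCl, imidazole, CH2Cl2, 0 °C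
Reagents that add atoms: tert-butyldimethylsilyl chloride, CC(C)(C)[Si](C)(C)Cl
Why: Standard O-silylation of a naphthol under a base too weak and a temperature too low to open the oxime ether ring.

Step 6
Reactants: 9 4-[(tert-butyldimethylsilyl)oxy]-8-methylnaphtho[1,8-de][1,2]oxazine; 3 N-{2-[(tert-butyldimethylsilyl)oxy]ethyl}-3-methoxybenzamide (2.2 equiv)
Product: 14 (R)-3'-[(tert-butyldimethylsilyl)oxy]-2-{2-[(tert-butyldimethylsilyl)oxy]ethyl}-7-methoxy-7'-methylspiro[isoindoline-1,2'-naphtho[1,8-bc]furan]-3-one, via dilithiated amide 10 (not isolated), via lithium cyanonaphtholate 11 (not isolated), via N–H ketimine 12 (not isolated), via N-acyliminium ion 13 (not isolated)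
Conditions: 3, s-BuLi (4.5 equiv), TMEDA, THF, −78 °C; add 9, −78 → 0 °C; aq NH4Cl wash, swap to toluene (crude, no purification); (R)-TRIP (10 mol %), Amberlite CG50, 4 Å MS, 40 °C
Reagents that add atoms: none
Why: Proposed new method: One equivalent of 10 removes the oxime-ether C–H that lies anti to the N–O bond (Kemp-type E2) and so opens the six-membered ring of 9 to nitrile and C8 naphtholate 11, a second equivalent adds to the nitrile carbon to give ketimine 12 after the quench, and the phosphoric acid then lets the amide nitrogen add to the protonated ketimine, expels the former ring nitrogen as NH3 (bound by the resin) and leaves ion pair 13, which O8–H captures, so that the ring O–N=C–C1–C8a–C8 returns as O–C–C1–C8a–C8. Closest known reaction types are the base-induced opening of naphtho[1,8-de][1,2]oxazines to 8-hydroxy-1-naphthonitriles, the addition of ortho-lithiated benzamides to nitriles, the phosphoric-acid-catalysed addition of heteroatom nucleophiles to N-acyl ketiminium ions of the 3-arylisoindolinone class and the resin-assisted removal of NH3 in the catalytic asymmetric Fischer indolisation; new are their union in one operation and the peri-naphthol as internal nucleophile. Both rings close 5-exo-trig, the lactam by attack of the amide N on the C=NH2+ carbon and the furan by attack of O8 on the C=N+ carbon. The single stereocentre forms in this last event inside the contact ion pair, where the phosphate, hydrogen-bonded to O8–H and walled by its 3,3'-aryl groups, decides toward which face of the planar iminium the naphthalene twists. The selectivities needed are secured by the substrates: C2 of 3 is the only position flanked by both directing groups, the aryl silyl ether keeps a C2 oxide from deactivating the nitrile, the alkyl silyl ether keeps the side-chain oxygen from closing an oxazolidine, and any direct 1,2-addition of 10 to the C=N bond of 9 converges on 12 through the same base-induced N–O cleavage. The ratio set under kinetic control should persist because the aryl ether oxygen of 14 is far less basic than the departing amine, so that re-ionisation is slow under the weak acid.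

Step 7
Reactants: 14 (R)-bis-silyl ether of the spiro lactam
Product: 15 (S)-3'-hydroxy-2-(2-hydroxyethyl)-7-methoxy-7'-methylspiro[isoindoline-1,2'-naphtho[1,8-bc]furan]-3-one (CNP0434366.2)
Conditions: TBAF, AcOH, THF, 0 °C
Reagents that add atoms: none
Why: Fluoride-induced desilylation of both ethers, buffered so that no free naphtholate persists; no bond at the stereocentre is touched, and the descriptor changes from R to S only because OSi outranks OMe in 14 whereas OH does not in 15.

Compound list
1 | 3-methoxybenzoyl chloride | COc1cccc(C(=O)Cl)c1 | starting material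
2 | 2-[(tert-butyldimethylsilyl)oxy]ethan-1-amine | NCCO[Si](C)(C)C(C)(C)C | starting material
3 | N-{2-[(tert-butyldimethylsilyl)oxy]ethyl}-3-methoxybenzamide | COc1cccc(C(=O)NCCO[Si](C)(C)C(C)(C)C)c1 | intermediate
4 | 6-methylnaphthalen-2-ol | Cc1ccc2cc(O)ccc2c1 | starting material
5 | 2-hydroxy-6-methylnaphthalene-1-carbaldehyde | Cc1ccc2c(C=O)c(O)ccc2c1 | intermediate
6 | (E)-2-hydroxy-6-methylnaphthalene-1-carbaldehyde oxime | Cc1ccc2c(/C=N/O)c(O)ccc2c1 | intermediate
7 | 6-methyl-1-(nitrosomethylidene)naphthalen-2(1H)-one | Cc1ccc2c(c1)C=CC(=O)C2=CN=O | intermediate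
8 | 8-methylnaphtho[1,8-de][1,2]oxazin-4-ol | Cc1cc2ccc(O)c3C=NOc(c1)c23 | intermediate
9 | 4-[(tert-butyldimethylsilyl)oxy]-8-methylnaphtho[1,8-de][1,2]oxazine | Cc1cc2ccc(O[Si](C)(C)C(C)(C)C)c3C=NOc(c1)c23 | intermediate
10 | C2,N-dilithiated amide 3 | [Li]c1c(OC)cccc1C(=O)N([Li])CCO[Si](C)(C)C(C)(C)C | intermediate
11 | lithium 7-[(tert-butyldimethylsilyl)oxy]-8-cyano-3-methylnaphthalen-1-olate | Cc1cc([O-])c2c(C#N)c(O[Si](C)(C)C(C)(C)C)ccc2c1.[Li+] | intermediate
12 | N–H ketimine joining C2 of amide 3 to C1 of the 2-silyloxy-8-hydroxy-6-methylnaphthalene | COc1cccc(C(=O)NCCO[Si](C)(C)C(C)(C)C)c1C(=N)c1c(O[Si](C)(C)C(C)(C)C)ccc2cc(C)cc(O)c12 | intermediate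
13 | 3-aryl-1-oxoisoindol-2-ium (N-acyliminium) ion, paired with the chiral phosphate | COc1cccc2c1C(c1c(O[Si](C)(C)C(C)(C)C)ccc3cc(C)cc(O)c13)=[N+](CCO[Si](C)(C)C(C)(C)C)C2=O | intermediate
14 | (R)-3'-[(tert-butyldimethylsilyl)oxy]-2-{2-[(tert-butyldimethylsilyl)oxy]ethyl}-7-methoxy-7'-methylspiro[isoindoline-1,2'-naphtho[1,8-bc]furan]-3-one | COc1cccc2c1[C@]1(Oc3cc(C)cc4ccc(O[Si](C)(C)C(C)(C)C)c1c34)N(CCO[Si](C)(C)C(C)(C)C)C2=O | intermediate
15 | (S)-3'-hydroxy-2-(2-hydroxyethyl)-7-methoxy-7'-methylspiro[isoindoline-1,2'-naphtho[1,8-bc]furan]-3-one | COc1cccc2c1[C@]1(Oc3cc(C)cc4ccc(O)c1c34)N(CCO)C2=O | target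

Total step count: 7. Longest linear sequence: 6 (steps 2 to 7, from 4).

Steps most likely to fail

Step 6. The facial selectivity of the ion-pair closure may be low, or uncatalysed closure may already occur during the quench. The fallback uses known chemistry and obtains the stereocentre by resolution instead of catalysis. It sets out from 9 and 3 and runs the same anionic sequence through 10, 11 and 12. The crude ketimine is then closed with trifluoroacetic acid in CH2Cl2, which should give the racemic bis-silyl ether F1. Buffered fluoride should give the racemic diol F2. Preparative HPLC on an amylose tris(3,5-dimethylphenylcarbamate) phase separates the unwanted (R)-enantiomer F3 from 15, where the route is rejoined.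

Step 4. Intermediate 7 may close through its carbonyl oxygen onto nitrogen (ortho-cyclisation) or add to itself faster than it reaches the peri carbon. The fallback builds the N–O–C8 link by cross-coupling instead of oxidation and sets out from 5. Silylation gives the aldehyde silyl ether F4. Pd(OAc)2-catalysed, aldehyde-directed peri C–H bromination with NBS (C2 is blocked) gives the 8-bromide F5. Pd-catalysed O-arylation of ethyl acetohydroximate (Cs2CO3, toluene) gives the O-aryl hydroximate F6. Aqueous HCl in dioxane unmasks the O-arylhydroxylamine, which condenses with the peri aldehyde and loses the silyl group, and the route is rejoined at 8.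

Step 7. Enantiomeric purity may erode, because a naphtholate unmasked by fluoride can push out O8 and open the ketal reversibly to the o-quinone methide. The fallback drops the aryl silyl ether altogether and sets out from 8, with step 5 omitted. With 3.3 equiv of 10 the sequence should run through the dilithium cyanonaphthalenediolate F7, the dihydroxy ketimine F8 and the iminium ion F9 to the mono-silyl ether F10. The remaining primary silyl ether of F10 is hydrolysed with AcOH/THF/H2O at rt, so that no naphtholate is generated once the stereocentre exists. The route is rejoined at 15.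

Further compounds
F1 | step 6 | racemic bis-silyl ether of the spiro lactam | COc1cccc2c1C1(Oc3cc(C)cc4ccc(O[Si](C)(C)C(C)(C)C)c1c34)N(CCO[Si](C)(C)C(C)(C)C)C2=O
F2 | step 6 | racemic 3'-hydroxy-2-(2-hydroxyethyl)-7-methoxy-7'-methylspiro[isoindoline-1,2'-naphtho[1,8-bc]furan]-3-one | COc1cccc2c1C1(Oc3cc(C)cc4ccc(O)c1c34)N(CCO)C2=O
F3 | step 6 | (R)-enantiomer of 15 | COc1cccc2c1[C@@]1(Oc3cc(C)cc4ccc(O)c1c34)N(CCO)C2=O
F4 | step 4 | 2-[(tert-butyldimethylsilyl)oxy]-6-methylnaphthalene-1-carbaldehyde | Cc1ccc2c(C=O)c(O[Si](C)(C)C(C)(C)C)ccc2c1
F5 | step 4 | 8-bromo-2-[(tert-butyldimethylsilyl)oxy]-6-methylnaphthalene-1-carbaldehyde | Cc1cc(Br)c2c(C=O)c(O[Si](C)(C)C(C)(C)C)ccc2c1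
F6 | step 4 | ethyl N-({7-[(tert-butyldimethylsilyl)oxy]-8-formyl-3-methylnaphthalen-1-yl}oxy)ethanimidate | CCOC(C)=NOc1cc(C)cc2ccc(O[Si](C)(C)C(C)(C)C)c(C=O)c12
F7 | step 7 | dilithium 1-cyano-6-methylnaphthalene-2,8-diolate | Cc1cc([O-])c2c(C#N)c([O-])ccc2c1.[Li+].[Li+]
F8 | step 7 | N–H ketimine with free C2 and C8 hydroxyls | COc1cccc(C(=O)NCCO[Si](C)(C)C(C)(C)C)c1C(=N)c1c(O)ccc2cc(C)cc(O)c12
F9 | step 7 | N-acyliminium ion with free C2 and C8 hydroxyls | COc1cccc2c1C(c1c(O)ccc3cc(C)cc(O)c13)=[N+](CCO[Si](C)(C)C(C)(C)C)C2=O
F10 | step 7 | (S)-2-{2-[(tert-butyldimethylsilyl)oxy]ethyl}-3'-hydroxy-7-methoxy-7'-methylspiro[isoindoline-1,2'-naphtho[1,8-bc]furan]-3-one | COc1cccc2c1[C@]1(Oc3cc(C)cc4ccc(O)c1c34)N(CCO[Si](C)(C)C(C)(C)C)C2=O
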